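## The problem

Compound 25 is a cis-fused 1,4,4a,5,8,8a-hexahydronaphthalen-5-one. Ring A (C1, C2, C3, C4, C4a, C8a) is a cyclohexene with a hexadecyl group on C2 of the C2=C3 bond and methyl esters on both allylic carbons C1 and C4; ring B (C4a, C5, C6, C7, C8, C8a) is a cyclohex-2-enone with the ketone at C5, an ester at C6 and a hexadecyl group at C7. The four stereocentres C1, C4, C4a and C8a are contiguous and all lie on ring A: H4, H4a, H8a and the C1 ester share one face, so the ring fusion is cis, the C4 ester is cis to C5 and the C1 ester is trans to C8. Ring B has no stereocentre of its own and can be closed last; C8a can direct C1 through a cyclic enolate, and a centre on C2 can direct C4 and C4a if the C4–C4a bond is formed intramolecularly. All four centres are epimerisable once the rings exist (C1 and C4 are allylic and alpha to esters, C4a is alpha to the C5 ketone), and the C2=C3 bond can slip into conjugation with either ester, so strong base, strong acid and long heating are excluded late in the route. Three methyl esters of similar reactivity rule out late hydride or organometallic steps. The feature that opens the structure is the unit O=C5–C4a–C4–C3=C2, a gamma,delta-unsaturated carbonyl group with its alkene inside ring A: this is the retron of a Claisen rearrangement that makes C4–C4a and breaks an O–C2 bond, so ring A can be traced back to a 2-alkenyl-3,4-dihydro-2H-pyran (ring atoms O, C2, C1, C8a, C4a, C5).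

## Retrosynthesis

**C6=C7 (ring B).** Cutting C6=C7 of 25 leads to the β-keto ester 23, in which C6 is an active methylene carbon and C7 a dialkyl ketone five atoms away. This cut removes ring B without touching a stereocentre, unlike the neighbouring C5–C6 or C7–C8 cuts made on the intact bicycle. The forward step is an intramolecular Knoevenagel condensation under buffered amine catalysis, which must leave H4a and the C2=C3 bond where they are.

**C5–C6.** Cutting C5–C6 of 23 removes the malonyl unit and leaves aldehyde 22 with the formyl carbon C5 on C4a. A diazoacetate homologation of the aldehyde (Roskamp reaction) is preferred to acylating an ester enolate with a C5 acid derivative, because it needs no base next to the epimerisable C4a and C4. Compound 22 is a monocyclic cyclohexene with all four stereocentres and both hexadecyl chains.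

**C4–C4a, with O joined to C2.** In 22, cutting C4–C4a and joining the C5 oxygen to C2 gives the 2-alkenyl-3,4-dihydro-2H-pyran 21. Other ring A cuts would create three or four contiguous centres at once or under basic conditions; this one creates only C4 and C4a, and both follow from one quaternary centre (C2) and one alkene geometry. The precursor is simpler by one carbocycle and two stereocentres. The forward rearrangement must pass through the ring-enforced boat and must be run free of acid.

**C3=C4 and the enol ether.** The (E)-enoate of 21 is cut at C3=C4 (Wittig olefination of the 2-formyl dihydropyran 20), and the enol ether C4a=C5 is taken back to lactol 18, a C5 aldehyde held by the tertiary C2 hydroxyl. An alpha-alkoxy aldehyde without alpha hydrogen gives the (E)-enoate directly and without a metal. Dehydrating before olefinating leaves a single aldehyde for the ylide. Both aldehydes of 18 come from the open-chain bis(dimethyl acetal) 17, whose only stereocentres are C1, C2 and C8a.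

**Lactone template.** In 17 the C1 ester and the C7 ketone are 1,5-related through C8a and C8. Reducing C7 to a carbinol and tying it to the C1 carboxyl gives δ-lactone 15 (through hydroxy ester 16). In this ring (O, carboxyl carbon, C1, C8a, C8, C7) the C7 carbinol can control C8a and C8a can control C1, while the lactone protects both the C1 carboxyl and the C7 oxygen. The forward steps are a methanolysis and an alcohol oxidation that erases the temporary centre.

**C1–C2.** Cutting C1–C2 of 15 is an aldol disconnection between the enolate of lactone 8 and a ketone that carries the two C2 substituents. A saturated dialkyl ketone would be enolisable and would offer little facial bias. Ynone 12 carries the future C2 hexadecyl chain as a hexadec-1-ynyl group: it is more electrophilic, has no acidic hydrogen on the chain side, and its two substituents differ strongly in size. Adduct 14 is therefore the aldol target and 15 follows by hydrogenation. The forward step must set C1 trans to the C8a side chain (ring control) and C2 through a chair transition state with the alkynyl group axial.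

**C8a–C4a and the lactone ring.** The side chain of 8 is removed by cutting C8a–C4a: conjugate addition of an allyl group to unsaturated lactone 4 gives 6, and ozonolysis with acetalisation gives 8. Lactone 4 is opened at C1=C8a (ring-closing metathesis of acrylate 3) and at the ester oxygen (acylation of homoallylic alcohol 2). Alcohol 2 comes from heptadecanal 1 by asymmetric allylboration, the only step in which a reagent introduces absolute configuration.

**Ynone.** Ynone 12 is cut between carbonyl and alkyne into 1-hexadecyne 9 and methyl dimethoxyacetate 10.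

## Roads not taken

**Alternative 1:** Ring B by an intermolecular Diels–Alder reaction (cut C4a–C5 and C8–C8a).
- Forward step: 2-hexadecyl-1,4-benzoquinone A1 reacts at its unsubstituted double bond with silyloxy diene A2 under a chiral oxazaborolidinium triflimide to give the cis-fused adduct A3.
- Merits: A3 has ring B fully substituted (C5 oxygen, C6 ester, C7 hexadecyl) and the cis fusion after one catalytic enantioselective step from two simple partners. In convergence and in steps to a bicyclic intermediate this road is better than the chosen one.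
- Weak points: A3 has ketones at C1 and C4 where the target needs CH–CO2Me. Two one-carbon homologations with removal of oxygen would have to set C1 and C4 afresh beside an ene-dione that aromatises to the hydroquinone with traces of acid or base, and C5 must still be oxidised.
- Comparison: the chosen plan sets against the short opening that every ring A carbon arrives at its final oxidation level and that C4 and C4a are fixed by a stereospecific pericyclic step, not by later reductions.

**Alternative 2:** Both rings by an intramolecular Diels–Alder reaction (cut C1–C2 and C4a–C8a, ring B atoms as tether).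
- Forward step: heating tetraene A4 adds the (E)-enoate C1=C8a across the diene C2=C3–C4=C4a and gives bicycle A5.
- Merits: two rings and the centres C1, C4a and C8a in one step from an acyclic precursor, which the chosen plan cannot match.
- Weak points: A5 has the ring A alkene at C3=C4, conjugated with the C4 ester, and a stereocentre at C2. The alkene must be moved to C2=C3 against conjugation, with C4 set by a kinetic protonation that destroys the C2 centre just made. C5 must be oxidised and the C6 ester introduced on an enone afterwards. Facial selectivity rests on one silyloxy centre in the tether, and A4 with its trisubstituted alkene is long to make.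
- Comparison: the chosen plan needs more steps before ring A exists, but after its key step only two bond-forming steps remain and no stereocentre depends on a protonation.

**Alternative 3:** Ring B by conjugate addition and aldol closure (cut the C7–hexadecyl bond and C5–C6).
- Forward step: lithium dihexadecylcuprate A7 adds at C7 of the alkynoate in aldehyde A6, and the allenolate closes onto the C5 aldehyde to give allylic alcohol A8; one oxidation then gives 25.
- Merits: A6 differs from 22 only in the C8 side chain and could come from the same rearrangement. The second hexadecyl chain enters late and convergently, and the epimerisable β-keto ester 23 is avoided. The two endgames are equal in step count, so here the alternative is at least as good.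
- Weak points: a basic organocopper reagent meets a free, epimerisable aldehyde and two methyl esters, and one hexadecyl group is lost per cuprate.
- Comparison: the chosen plan sets against it that the C7 oxygen is not an extra group to install. It is the controlling carbinol of the lactone relay and becomes the C7 ketone at no cost, which a propargylic ester side chain could not provide.

Key step: step 14

## Route

Remark: atom labels C1–C8a of 25 are used for the atoms that become them in all earlier compounds. The side-chain ketone is carried unprotected from 17 onward, and lactol 18 is used as its mixture of C5 epimers, which converge in step 12.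

Step 1
Reactants: 1 heptadecanal
Product: 2 (S)-eicos-1-en-4-ol
Conditions: (+)-Ipc2B(allyl) [from (+)-Ipc2BOMe and allylMgBr], Et2O, −78 °C; then NaOH, H2O2
Reagents that add atoms: (+)-B-allyldiisopinocampheylborane, C=CCB([C@H]1C[C@H]2C[C@@H]([C@@H]1C)C2(C)C)[C@H]1C[C@H]2C[C@@H]([C@@H]1C)C2(C)C
Why: Asymmetric allylboration of an aldehyde through a closed chair transition state; the isopinocampheyl groups of this antipode should deliver the allyl group to the face of 1 that gives the (S)-carbinol C7, the temporary centre from which all others are relayed.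

Step 2
Reactants: 2 (S)-eicos-1-en-4-ol
Product: 3 (S)-eicos-1-en-4-yl acrylate
Conditions: acryloyl chloride, Et3N, DMAP (cat.), CH2Cl2, 0 °C
Reagents that add atoms: acryloyl chloride, C=CC(=O)Cl
Why: O-Acylation of a secondary alcohol with an acid chloride; no stereocentre is touched.

Step 3
Reactants: 3 (S)-eicos-1-en-4-yl acrylate
Product: 4 (S)-6-hexadecyl-5,6-dihydro-2H-pyran-2-one
Conditions: second-generation Grubbs catalyst (3 mol %), CH2Cl2 (0.005 M), 40 °C
Reagents that add atoms: none
Why: Ring-closing olefin metathesis of an acrylate with a terminal alkene, driven by loss of ethene; the six-membered unsaturated lactone is the favoured ring and C7 is untouched.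

Step 4
Reactants: 4 (S)-6-hexadecyl-5,6-dihydro-2H-pyran-2-one
Product: 6 (4S,6S)-4-allyl-6-hexadecyltetrahydro-2H-pyran-2-one, via silyl ketene acetal 5 (not isolated)
Conditions: allylMgBr, CuBr·SMe2 (20 mol %), Me3SiCl, THF, −78 °C; aq. NH4Cl
Reagents that add atoms: allylmagnesium bromide, C=CC[Mg]Br
Why: Copper-catalysed conjugate addition of a Grignard reagent with in situ silylation; the allyl group should enter C8a axially on the half-chair face anti to the pseudo-equatorial C7 hexadecyl group, giving the 4,6-trans lactone as is general for 6-alkyl-5,6-dihydropyran-2-ones.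

Step 5
Reactants: 6 (4S,6S)-4-allyl-6-hexadecyltetrahydro-2H-pyran-2-one
Product: 8 (4R,6S)-4-(2,2-dimethoxyethyl)-6-hexadecyltetrahydro-2H-pyran-2-one, via lactone aldehyde 7 (not isolated)
Conditions: O3, CH2Cl2/MeOH, −78 °C; Me2S; then HC(OMe)3, PPTS (cat.), rt
Reagents that add atoms: ozone, [O-][O+]=O; trimethyl orthoformate, COC(OC)OC
Why: Ozonolysis with reductive work-up followed by acid-catalysed acetalisation in the same flask; the only alkene is cleaved to the C5 aldehyde, which is masked at once so that it survives the enolate and hydrogenation steps.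

Step 6
Reactants: 9 1-hexadecyne; 10 methyl dimethoxyacetate
Product: 12 1,1-dimethoxyoctadec-3-yn-2-one, via lithium hexadecynide 11 (not isolated)
Conditions: n-BuLi, THF, −78 °C; then 10, −78 °C; aq. NH4Cl
Reagents that add atoms: none
Why: Acylation of a lithium acetylide with an alpha,alpha-dialkoxy ester; the chelated tetrahedral alkoxide should persist at −78 °C, so the ketone is released only on quench and a second addition is avoided.

Step 7
Reactants: 8 (4R,6S)-4-(2,2-dimethoxyethyl)-6-hexadecyltetrahydro-2H-pyran-2-one; 12 1,1-dimethoxyoctadec-3-yn-2-one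
Product: 14 (3S,4R,6S)-4-(2,2-dimethoxyethyl)-6-hexadecyl-3-[(2S)-2-hydroxy-1,1-dimethoxyoctadec-3-yn-2-yl]tetrahydro-2H-pyran-2-one, via lithium enolate 13 (not isolated)
Conditions: LiN(i-Pr)2, THF, −78 °C; then 12, −78 °C; AcOH quench at −78 °C
Reagents that add atoms: none
Why: Lithium enolate aldol addition to an activated ynone (1,2-addition at −78 °C). C1 is set by attack anti to the adjacent C8a side chain of the lactone enolate. C2 is set in the closed chair transition state of the ring-fixed (E)-enolate, where the slender alkynyl group (the masked hexadecyl chain) should take the axial site and the branched dimethoxymethyl group the equatorial one.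

Step 8
Reactants: 14 aldol adduct (alkyne)
Product: 15 (3S,4R,6S)-4-(2,2-dimethoxyethyl)-6-hexadecyl-3-[(2R)-2-hydroxy-1,1-dimethoxyoctadecan-2-yl]tetrahydro-2H-pyran-2-one
Conditions: H2 (1 atm), Pd/C, EtOAc, rt
Reagents that add atoms: none
Why: Heterogeneous hydrogenation of the alkyne to the alkane turns the alkynyl group into the C2 hexadecyl chain; acetals, lactone and tertiary alcohol are inert and no stereocentre is affected.

Step 9
Reactants: 15 saturated lactone
Product: 16 methyl (2S,3R)-3-(dimethoxymethyl)-3-hydroxy-2-[(3R,5S)-5-hydroxy-1,1-dimethoxyhenicosan-3-yl]nonadecanoate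
Conditions: K2CO3 (0.3 equiv), MeOH, 0 °C to rt; crude product taken on directly
Reagents that add atoms: methanol, CO
Why: Base-catalysed transesterification (methanolysis) of the δ-lactone releases the C1 methyl ester and the C7 alcohol; carbonate at low temperature should not trigger retro-aldol cleavage of the tertiary β-hydroxy ester, and immediate oxidation prevents relactonisation.

Step 10
Reactants: 16 hydroxy ester
Product: 17 methyl (2S,3R)-3-(dimethoxymethyl)-3-hydroxy-2-[(3S)-1,1-dimethoxy-5-oxohenicosan-3-yl]nonadecanoate
Conditions: Dess–Martin periodinane, pyridine, CH2Cl2, rt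
Reagents that add atoms: none
Why: Dess–Martin oxidation of the secondary alcohol to the C7 ketone erases the temporary stereocentre; the tertiary alcohol and the acetals are untouched.

Step 11
Reactants: 17 keto ester bis(acetal)
Product: 18 methyl (2R,3S,4S)-2-formyl-2-hexadecyl-6-hydroxy-4-(2-oxooctadecyl)tetrahydro-2H-pyran-3-carboxylate (lactol; both C5 epimers)
Conditions: 2 M HCl, THF, 40 °C
Reagents that add atoms: water, O
Why: Acid-catalysed acetal hydrolysis; the C5 aldehyde is trapped by the tertiary C2 hydroxyl as the six-membered lactol, while the C3 aldehyde, which has no alpha hydrogen, stays free.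

Step 12
Reactants: 18 lactol aldehyde
Product: 20 methyl (2R,3S,4R)-2-formyl-2-hexadecyl-4-(2-oxooctadecyl)-3,4-dihydro-2H-pyran-3-carboxylate, via anomeric mesylate 19 (not isolated)
Conditions: MsCl, Et3N, CH2Cl2, 0 °C to 40 °C
Reagents that add atoms: none
Why: Dehydration of a lactol through its sulfonate (elimination to the cyclic enol ether), a standard route from 2-hydroxytetrahydropyrans to 3,4-dihydro-2H-pyrans; the non-enolisable aldehyde and the ketone should not react.

Step 13
Reactants: 20 2-formyl dihydropyran
Product: 21 methyl (2S,3S,4R)-2-hexadecyl-2-[(E)-3-methoxy-3-oxoprop-1-en-1-yl]-4-(2-oxooctadecyl)-3,4-dihydro-2H-pyran-3-carboxylate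
Conditions: Ph3P=CHCO2Me, toluene, 50 °C
Reagents that add atoms: methyl (triphenylphosphoranylidene)acetate, COC(=O)C=P(c1ccccc1)(c1ccccc1)c1ccccc1
Why: Wittig olefination with a stabilised ylide is (E)-selective and takes the alpha-alkoxy aldehyde but not the ketone; the temperature stays far below that of the rearrangement.

Step 14
Reactants: 21 2-alkenyl-3,4-dihydro-2H-pyran
Product: 22 dimethyl (1S,4R,5S,6R)-5-formyl-2-hexadecyl-6-(2-oxooctadecyl)cyclohex-2-ene-1,4-dicarboxylate
Conditions: degassed o-xylene (0.02 M), BHT (cat.), base-washed sealed tube, 180 °C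
Reagents that add atoms: none
Why: Concerted [3,3]-sigmatropic (Claisen) rearrangement of the allyl vinyl ether C4a=C5–O–C2–C3=C4: the O–C2 bond breaks while C4–C4a forms. The closest known reaction type is the thermal rearrangement of 2-alkenyl-3,4-dihydro-2H-pyrans to cyclohex-3-enecarbaldehydes. Ring A (C1, C2, C3, C4, C4a, C8a) closes in the pericyclic step itself through a boat-like, bicyclo[2.2.2]octene-shaped transition state that the pyran ring enforces, and the heterocycle opens to the C5 aldehyde, whose C=O bond makes the step irreversible. C4a is controlled by C2: the alkenyl group can only reach the enol ether face on which it stands, the face anti to the C8a side chain, so the formyl group ends cis to the C8 chain. C4 is controlled by the (E) geometry of the enoate: in the boat the C4 hydrogen points to the C1–C8a bridge and the ester to the side of the departing C5–O unit, which places the C4 ester cis to the formyl group. C1 and C8a are spectators and stay trans. The step therefore needs only intact (E) geometry and the absence of acid (enol ether hydrolysis) and base (C1 epimerisation), secured by the Wittig step and neutral, scavenged conditions; there is no regiochemical choice because the array has one allyl and one vinyl ether terminus.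

Step 15
Reactants: 22 ring A aldehyde
Product: 23 dimethyl (1S,4R,5S,6R)-2-hexadecyl-5-(3-methoxy-3-oxopropanoyl)-6-(2-oxooctadecyl)cyclohex-2-ene-1,4-dicarboxylate
Conditions: methyl diazoacetate, SnCl2 (10 mol %), CH2Cl2, rt
Reagents that add atoms: methyl diazoacetate, COC(=O)C=[N+]=[N-]
Why: Roskamp homologation: SnCl2-catalysed addition of the diazo ester to the aldehyde and 1,2-hydride shift with loss of N2 give the β-keto ester; ketones react far more slowly, and the mild Lewis acid should not epimerise C4a.

Step 16
Reactants: 23 β-keto ester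
Product: 25 trimethyl (1S,4R,4aS,8aR)-2,7-dihexadecyl-5-oxo-1,4,4a,5,8,8a-hexahydronaphthalene-1,4,6-tricarboxylate (CNP0149813.1), via ring B aldol 24 (not isolated)
Conditions: piperidine (cat.), AcOH (cat.), toluene, 4 Å MS, rt to 40 °C
Reagents that add atoms: none
Why: Intramolecular Knoevenagel condensation: the active methylene carbon C6 adds to the C7 ketone in a 6-exo-trig aldol closure of ring B and water is lost to give the conjugated enone ester; buffered amine catalysis at low temperature is chosen to leave the cis ring fusion and the C2=C3 position untouched.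

## Compound list

1 | heptadecanal | CCCCCCCCCCCCCCCCC=O | starting material
2 | (S)-eicos-1-en-4-ol | C=CC[C@@H](O)CCCCCCCCCCCCCCCC | intermediate
3 | (S)-eicos-1-en-4-yl acrylate | C=CC[C@@H](OC(=O)C=C)CCCCCCCCCCCCCCCC | intermediate
4 | (S)-6-hexadecyl-5,6-dihydro-2H-pyran-2-one | O=C1C=CC[C@H](CCCCCCCCCCCCCCCC)O1 | intermediate
5 | trimethylsilyl ketene acetal of 6 (4-allyl-2-hexadecyl-6-trimethylsilyloxy-3,4-dihydro-2H-pyran, 2,4-trans) | C[Si](C)(C)OC1=C[C@@H](CC=C)C[C@H](CCCCCCCCCCCCCCCC)O1 | intermediate (not isolated)
6 | (4S,6S)-4-allyl-6-hexadecyltetrahydro-2H-pyran-2-one | O=C1O[C@@H](CCCCCCCCCCCCCCCC)C[C@H](CC=C)C1 | intermediate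
7 | 2-[(2S,4R)-2-hexadecyl-6-oxotetrahydro-2H-pyran-4-yl]acetaldehyde | O=C1O[C@@H](CCCCCCCCCCCCCCCC)C[C@H](CC=O)C1 | intermediate (not isolated)
8 | (4R,6S)-4-(2,2-dimethoxyethyl)-6-hexadecyltetrahydro-2H-pyran-2-one | O=C1O[C@@H](CCCCCCCCCCCCCCCC)C[C@H](CC(OC)OC)C1 | intermediate
9 | 1-hexadecyne | C#CCCCCCCCCCCCCCC | starting material
10 | methyl dimethoxyacetate | COC(OC)C(=O)OC | starting material
11 | lithium hexadec-1-yn-1-ide | [Li]C#CCCCCCCCCCCCCCC | intermediate (not isolated)
12 | 1,1-dimethoxyoctadec-3-yn-2-one | COC(OC)C(=O)C#CCCCCCCCCCCCCCC | intermediate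
13 | lithium enolate of 8 | [Li]OC1=C[C@@H](CC(OC)OC)C[C@H](CCCCCCCCCCCCCCCC)O1 | intermediate (not isolated)
14 | (3S,4R,6S)-4-(2,2-dimethoxyethyl)-6-hexadecyl-3-[(2S)-2-hydroxy-1,1-dimethoxyoctadec-3-yn-2-yl]tetrahydro-2H-pyran-2-one | O=C1O[C@@H](CCCCCCCCCCCCCCCC)C[C@H](CC(OC)OC)[C@H]1[C@](O)(C#CCCCCCCCCCCCCCC)C(OC)OC | intermediate
15 | (3S,4R,6S)-4-(2,2-dimethoxyethyl)-6-hexadecyl-3-[(2R)-2-hydroxy-1,1-dimethoxyoctadecan-2-yl]tetrahydro-2H-pyran-2-one | O=C1O[C@@H](CCCCCCCCCCCCCCCC)C[C@H](CC(OC)OC)[C@H]1[C@](O)(CCCCCCCCCCCCCCCC)C(OC)OC | intermediate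
16 | methyl (2S,3R)-3-(dimethoxymethyl)-3-hydroxy-2-[(3R,5S)-5-hydroxy-1,1-dimethoxyhenicosan-3-yl]nonadecanoate | CCCCCCCCCCCCCCCC[C@](O)(C(OC)OC)[C@@H](C(=O)OC)[C@@H](CC(OC)OC)C[C@@H](O)CCCCCCCCCCCCCCCC | intermediate
17 | methyl (2S,3R)-3-(dimethoxymethyl)-3-hydroxy-2-[(3S)-1,1-dimethoxy-5-oxohenicosan-3-yl]nonadecanoate | CCCCCCCCCCCCCCCC[C@](O)(C(OC)OC)[C@@H](C(=O)OC)[C@@H](CC(OC)OC)CC(=O)CCCCCCCCCCCCCCCC | intermediate
18 | methyl (2R,3S,4S)-2-formyl-2-hexadecyl-6-hydroxy-4-(2-oxooctadecyl)tetrahydro-2H-pyran-3-carboxylate (lactol, both epimers at the hemiacetal carbon) | CCCCCCCCCCCCCCCC[C@@]1(C=O)OC(O)C[C@@H](CC(=O)CCCCCCCCCCCCCCCC)[C@@H]1C(=O)OC | intermediate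
19 | anomeric mesylate of 18 | CCCCCCCCCCCCCCCC[C@@]1(C=O)OC(OS(C)(=O)=O)C[C@@H](CC(=O)CCCCCCCCCCCCCCCC)[C@@H]1C(=O)OC | intermediate (not isolated)
20 | methyl (2R,3S,4R)-2-formyl-2-hexadecyl-4-(2-oxooctadecyl)-3,4-dihydro-2H-pyran-3-carboxylate | CCCCCCCCCCCCCCCC[C@@]1(C=O)OC=C[C@@H](CC(=O)CCCCCCCCCCCCCCCC)[C@@H]1C(=O)OC | intermediate
21 | methyl (2S,3S,4R)-2-hexadecyl-2-[(E)-3-methoxy-3-oxoprop-1-en-1-yl]-4-(2-oxooctadecyl)-3,4-dihydro-2H-pyran-3-carboxylate | CCCCCCCCCCCCCCCC[C@@]1(/C=C/C(=O)OC)OC=C[C@@H](CC(=O)CCCCCCCCCCCCCCCC)[C@@H]1C(=O)OC | intermediate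
22 | dimethyl (1S,4R,5S,6R)-5-formyl-2-hexadecyl-6-(2-oxooctadecyl)cyclohex-2-ene-1,4-dicarboxylate | CCCCCCCCCCCCCCCCC1=C[C@@H](C(=O)OC)[C@@H](C=O)[C@@H](CC(=O)CCCCCCCCCCCCCCCC)[C@@H]1C(=O)OC | intermediate
23 | dimethyl (1S,4R,5S,6R)-2-hexadecyl-5-(3-methoxy-3-oxopropanoyl)-6-(2-oxooctadecyl)cyclohex-2-ene-1,4-dicarboxylate | CCCCCCCCCCCCCCCCC1=C[C@@H](C(=O)OC)[C@@H](C(=O)CC(=O)OC)[C@@H](CC(=O)CCCCCCCCCCCCCCCC)[C@@H]1C(=O)OC | intermediate
24 | trimethyl (1S,4R,4aS,8aR)-2,7-dihexadecyl-7-hydroxy-5-oxo-1,4,4a,5,6,7,8,8a-octahydronaphthalene-1,4,6-tricarboxylate (C6 and C7 unassigned) | CCCCCCCCCCCCCCCCC1=C[C@@H](C(=O)OC)[C@H]2C(=O)C(C(=O)OC)C(O)(CCCCCCCCCCCCCCCC)C[C@H]2[C@@H]1C(=O)OC | intermediate (not isolated)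
25 | trimethyl (1S,4R,4aS,8aR)-2,7-dihexadecyl-5-oxo-1,4,4a,5,8,8a-hexahydronaphthalene-1,4,6-tricarboxylate (CNP0149813.1) | CCCCCCCCCCCCCCCCC1=C[C@@H](C(=O)OC)[C@H]2C(=O)C(C(=O)OC)=C(CCCCCCCCCCCCCCCC)C[C@H]2[C@@H]1C(=O)OC | target

## Step count and least certain steps

Total step count: 16. Longest linear sequence: 15 steps (1 to 25 through steps 1–5 and 7–16); step 6 is a one-step branch that joins at step 7.

**Step 14 (key step).** The most likely failure is thermal: the temperature needed may exceed what the enol ether, the (E)-enoate and the epimerisable C1 tolerate, so decomposition or loss of alkene geometry could outrun the rearrangement. The quaternary C2 and the cis C1 ester crowd the boat and may raise the barrier. Fallback: replace the enol ether by a lactone enolate, which rearranges at much lower temperature. Setting out from lactol 18, oxidation with Ag2CO3 on Celite should give the lactone aldehyde F1. Wittig olefination with Ph3P=CHCO2Me then gives the lactone enoate F2. t-BuMe2SiOTf and Et3N convert the lactone into its silyl ketene acetal and the side-chain ketone into its silyl enol ether, the bis-silyl compound F3. Warming in toluene (80–110 °C) should bring about the Ireland–Claisen ring contraction through the same boat, and dilute acid work-up gives the ring A carboxylic acid F4. Activation with 1,1′-carbonyldiimidazole and reaction with MgCl2 and KO2CCH2CO2Me return to the route at β-keto ester 23.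

**Step 7.** The most likely failure is poor facial selectivity at the ketone carbon C2, because ester-type enolates distinguish the two ketone substituents less sharply than ketone enolates, and a boat transition state or lithium coordination by an acetal oxygen could even reverse the preference. Fallback: exchange the roles of the two ketone substituents, so that the reverse preference gives the same C2 configuration. The enolate of 8 is added to 1-(trimethylsilyl)nonadec-1-yn-3-one F5 (hexadecyl present as such, alkyne as precursor of the enoate) to give the tertiary alcohol F6. K2CO3 in MeOH opens the lactone and removes the silyl group, giving the ethynyl diol ester F7; Dess–Martin oxidation gives the ketone F8. Semihydrogenation over Pd/CaCO3 poisoned with Pb(OAc)2 gives the vinyl carbinol F9, and cross-metathesis with methyl acrylate (second-generation Hoveyda–Grubbs catalyst) gives the (E)-enoate F10. Mild aqueous acid gives the lactol F11, and MsCl/Et3N dehydration returns to the route at 21.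

**Step 12 (with step 11).** The most likely failure is incomplete or misdirected dehydration. Lactol 18 can close a second hemiacetal bridge onto the neighbouring C3 aldehyde or onto the C7 ketone, and these forms compete for the sulfonylating agent. Fallback: olefinate before the enol ether is made, with C5 masked as an ester. Setting out from 18, Ac2O and pyridine give the anomeric acetate F12, Wittig olefination gives the acetate enoate F13, and loss of acetic acid induced by Me3SiOTf and i-Pr2NEt at low temperature returns to the route at 21.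

**Step 4.** The most likely failure is 1,2-addition of the allyl Grignard reagent to the lactone carbonyl or eroded trans selectivity, since allylcopper species are less dependable conjugate donors than alkyl or vinyl cuprates. Fallback: setting out from 4, vinylMgBr with CuI and Me3SiCl gives the trans vinyl lactone F14. Hydroboration with 9-BBN and oxidation with NaBO3 give the primary alcohol F15. Dess–Martin oxidation gives aldehyde 7, now isolated, which is acetalised to 8 as in step 5.

**Step 9.** The most likely failure is an unfavourable ring-opening equilibrium or relactonisation of 16 before it is oxidised, because the substituted δ-lactone is a stable ring. Fallback: open the lactone irreversibly. Setting out from 15, LiOH in aqueous THF gives the hydroxy carboxylate, which is oxidised in the same aqueous phase with TEMPO, NaOCl and KBr to the keto acid F16; Me3SiCHN2 then gives 17.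

**Step 16.** The most likely failure is epimerisation at C4a (cis to trans ring fusion) or migration of the C2=C3 bond under amine catalysis, since H4a is alpha to the C5 ketone. Fallback: separate addition from elimination under non-basic activation. Setting out from 23, TiCl4 and Et3N at −78 °C should stop at aldol 24, which is isolated and dehydrated with Burgess reagent to 25; no new compound is needed.

## Further compounds

F1 | step 14 | methyl (2R,3S,4R)-2-formyl-2-hexadecyl-6-oxo-4-(2-oxooctadecyl)tetrahydro-2H-pyran-3-carboxylate (lactone aldehyde) | CCCCCCCCCCCCCCCC[C@@]1(C=O)OC(=O)C[C@@H](CC(=O)CCCCCCCCCCCCCCCC)[C@@H]1C(=O)OC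
F2 | step 14 | methyl (2S,3S,4R)-2-hexadecyl-2-[(E)-3-methoxy-3-oxoprop-1-en-1-yl]-6-oxo-4-(2-oxooctadecyl)tetrahydro-2H-pyran-3-carboxylate (lactone enoate) | CCCCCCCCCCCCCCCC[C@@]1(/C=C/C(=O)OC)OC(=O)C[C@@H](CC(=O)CCCCCCCCCCCCCCCC)[C@@H]1C(=O)OC
F3 | step 14 | tert-butyldimethylsilyl ketene acetal of F2 with the side-chain ketone as its silyl enol ether (bis-silyl compound) | CCCCCCCCCCCCCCCC[C@@]1(/C=C/C(=O)OC)OC(O[Si](C)(C)C(C)(C)C)=C[C@@H](CC(O[Si](C)(C)C(C)(C)C)=CCCCCCCCCCCCCCCC)[C@@H]1C(=O)OC
F4 | step 14 | ring A carboxylic acid (CO2H in place of CHO of 22, other centres as in 22) | CCCCCCCCCCCCCCCCC1=C[C@@H](C(=O)OC)[C@@H](C(=O)O)[C@@H](CC(=O)CCCCCCCCCCCCCCCC)[C@@H]1C(=O)OC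
F5 | step 7 | 1-(trimethylsilyl)nonadec-1-yn-3-one | C[Si](C)(C)C#CC(=O)CCCCCCCCCCCCCCCC
F6 | step 7 | (3S,4R,6S)-4-(2,2-dimethoxyethyl)-6-hexadecyl-3-[3-hydroxy-1-(trimethylsilyl)nonadec-1-yn-3-yl]tetrahydro-2H-pyran-2-one (carbinol configured as C2 of 21) | O=C1O[C@@H](CCCCCCCCCCCCCCCC)C[C@H](CC(OC)OC)[C@H]1[C@](O)(CCCCCCCCCCCCCCCC)C#C[Si](C)(C)C
F7 | step 7 | methyl 3-ethynyl-3-hydroxy-2-[(3R,5S)-5-hydroxy-1,1-dimethoxyhenicosan-3-yl]nonadecanoate | CCCCCCCCCCCCCCCC[C@](O)(C#C)[C@@H](C(=O)OC)[C@@H](CC(OC)OC)C[C@@H](O)CCCCCCCCCCCCCCCC
F8 | step 7 | methyl 3-ethynyl-3-hydroxy-2-(1,1-dimethoxy-5-oxohenicosan-3-yl)nonadecanoate | CCCCCCCCCCCCCCCC[C@](O)(C#C)[C@@H](C(=O)OC)[C@@H](CC(OC)OC)CC(=O)CCCCCCCCCCCCCCCC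
F9 | step 7 | methyl 3-hydroxy-3-vinyl-2-(1,1-dimethoxy-5-oxohenicosan-3-yl)nonadecanoate | CCCCCCCCCCCCCCCC[C@](O)(C=C)[C@@H](C(=O)OC)[C@@H](CC(OC)OC)CC(=O)CCCCCCCCCCCCCCCC
F10 | step 7 | methyl 3-hydroxy-3-[(E)-3-methoxy-3-oxoprop-1-en-1-yl]-2-(1,1-dimethoxy-5-oxohenicosan-3-yl)nonadecanoate | CCCCCCCCCCCCCCCC[C@](O)(/C=C/C(=O)OC)[C@@H](C(=O)OC)[C@@H](CC(OC)OC)CC(=O)CCCCCCCCCCCCCCCC
F11 | step 7 | lactol enoate (6-hydroxy-tetrahydropyran analogue of 21, both epimers at the hemiacetal carbon) | CCCCCCCCCCCCCCCC[C@@]1(/C=C/C(=O)OC)OC(O)C[C@@H](CC(=O)CCCCCCCCCCCCCCCC)[C@@H]1C(=O)OC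
F12 | step 12 | anomeric acetate of 18 | CCCCCCCCCCCCCCCC[C@@]1(C=O)OC(OC(C)=O)C[C@@H](CC(=O)CCCCCCCCCCCCCCCC)[C@@H]1C(=O)OC
F13 | step 12 | anomeric acetate with (E)-enoate on C2 | CCCCCCCCCCCCCCCC[C@@]1(/C=C/C(=O)OC)OC(OC(C)=O)C[C@@H](CC(=O)CCCCCCCCCCCCCCCC)[C@@H]1C(=O)OC
F14 | step 4 | (4S,6S)-6-hexadecyl-4-vinyltetrahydro-2H-pyran-2-one | O=C1O[C@@H](CCCCCCCCCCCCCCCC)C[C@H](C=C)C1
F15 | step 4 | (4S,6S)-6-hexadecyl-4-(2-hydroxyethyl)tetrahydro-2H-pyran-2-one | O=C1O[C@@H](CCCCCCCCCCCCCCCC)C[C@H](CCO)C1
F16 | step 9 | (2S,3R)-3-(dimethoxymethyl)-3-hydroxy-2-[(3S)-1,1-dimethoxy-5-oxohenicosan-3-yl]nonadecanoic acid | CCCCCCCCCCCCCCCC[C@](O)(C(OC)OC)[C@@H](C(=O)O)[C@@H](CC(OC)OC)CC(=O)CCCCCCCCCCCCCCCC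
F0 | step 16 | none | none
A1 | alternative 1 | 2-hexadecyl-1,4-benzoquinone | CCCCCCCCCCCCCCCCC1=CC(=O)C=CC1=O
A2 | alternative 1 | methyl (Z)-2-[(tert-butyldimethylsilyloxy)methylidene]-3-methylidenenonadecanoate (silyloxy diene) | C=C(CCCCCCCCCCCCCCCC)/C(C(=O)OC)=C/O[Si](C)(C)C(C)(C)C
A3 | alternative 1 | cis-fused quinone Diels–Alder adduct (C1 and C4 ketones, C5 silyl ether, C6 ester, C2 and C7 hexadecyl) | CCCCCCCCCCCCCCCCC1=CC(=O)[C@H]2[C@@H](O[Si](C)(C)C(C)(C)C)C(C(=O)OC)=C(CCCCCCCCCCCCCCCC)C[C@H]2C1=O
A4 | alternative 2 | acyclic tetraene diester for the intramolecular Diels–Alder reaction | CCCCCCCCCCCCCCCC/C=C/C(C(=O)OC)=C/[C@H](O[Si](C)(C)C(C)(C)C)/C=C(/CCCCCCCCCCCCCCCC)C/C=C/C(=O)OC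
A5 | alternative 2 | cis-fused intramolecular Diels–Alder adduct (C3=C4 enoate, C5 silyl ether) | CCCCCCCCCCCCCCCC[C@H]1C=C(C(=O)OC)[C@H]2[C@H](O[Si](C)(C)C(C)(C)C)C=C(CCCCCCCCCCCCCCCC)C[C@H]2[C@@H]1C(=O)OC
A6 | alternative 3 | ring A aldehyde with a 4-methoxy-4-oxobut-2-ynyl side chain on C8a | CCCCCCCCCCCCCCCCC1=C[C@@H](C(=O)OC)[C@@H](C=O)[C@@H](CC#CC(=O)OC)[C@@H]1C(=O)OC
A7 | alternative 3 | lithium dihexadecylcuprate | [Li+].CCCCCCCCCCCCCCCC[Cu-]CCCCCCCCCCCCCCCC
A8 | alternative 3 | C5 allylic alcohol of the target skeleton | CCCCCCCCCCCCCCCCC1=C[C@@H](C(=O)OC)[C@H]2[C@H](O)C(C(=O)OC)=C(CCCCCCCCCCCCCCCC)C[C@H]2[C@@H]1C(=O)OC
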